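# Proposed synthesis of CNP0302404.1 (compound 19)

Atom labels used below: outer dioxane O-1, C-2, C-3, O-4 (fused to ring A at C-4a/C-8a, propenal on C-6); inner dioxane O-1', C-2', C-3', O-4' (fused to ring B at C-4a'/C-8a'); ring B is bonded through C-6' to C-3; ring C is the catechol on C-2'.

## Analysis of the target

Target 19 is a sesquineolignan of three C6–C3 units: ring A carries the (E)-propenal, ring B is the central arene and ring C is a free catechol, joined by two 2,3-dihydro-1,4-benzodioxine rings. It has four stereocentres in two vicinal pairs: C-2 (S, CH2OH) and C-3 (S, ring B) are trans, whereas C-2' (R, ring C) and C-3' (S, CH2OH) are cis. Ring B insulates the pairs from each other, so neither can direct the other and each needs its own source of absolute configuration. The rings also differ in regiochemistry: in the outer ring the oxygen para to the side chain (O-1) sits on the CH2OH carbon C-2, while in the inner ring the para oxygen O-1' sits on the benzylic carbon C-2'. Sensitive groups are the enal, the oxidisable catechol and the two benzylic aryl ether bonds C-3–O-4 and C-2'–O-1'. These bonds ionise under acid and, once the para oxygen is a free phenol, open to quinone methides under base; by either path a cis ring relaxes to trans. The difficulty is therefore a contra-thermodynamic cis ring next to a trans ring, because the usual ring closures at the benzylic carbon give trans for both. The feature the plan exploits is that each dioxane has two O–C(sp3) bonds and two O–C(aryl) bonds (inner ring: O-1'–C-2', O-4'–C-3', C-8a'–O-1', C-4a'–O-4'). Forming an O–C(aryl) bond leaves the carbinol carbon untouched and forming an O–C(sp3) bond by SN2 inverts it, so a trans-epoxide read through one bond of each kind can only give the cis ring.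

## Retrosynthetic reasoning

**19 to 18.** The C=C bond of the propenal next to ring A is cut. The enal is the most fragile group, so it is made last by a Wittig two-carbon homologation with a formyl-stabilised ylide. As an aryl aldehyde the C-6 substituent tolerates base, acid, copper and hydrogen, and it is the para acceptor needed for fluoride displacement in the outer-ring annulation.

**18 to 17.** Three O-benzyl bonds are cut (two on ring C, one on the inner CH2OH). Hydrogenolysis is neutral, so the cis ring meets neither acid nor base once its para phenol is free, and it must precede the alkene.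

**17 to 10 and 15 (key disconnection).** The inner ring is cut at O-1'–C-2' and at C-4a'–O-4', not at its two O–C(sp3) bonds. The classical cut ends with closure at the benzylic carbon through a cation or quinone methide and gives trans. Here the phenoxide of 10 attacks the benzylic carbon of the trans-epoxide 15 with inversion, and the liberated alkoxide is arylated at the iodine-bearing carbon with retention. The gains are convergence (two halves of similar size), regiochemistry fixed by which position of ring B carries OH and which carries iodine, and both inner stereocentres taken from one Sharpless event. The forward reaction must give benzylic regioselectivity, a clean SN2 opening and six-membered O-arylation.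

**10 to 8.** C-3 is epimerised and the ring-B phenol unmasked. The inversion/retention logic makes a cis ring from any trans-epoxide, and the outer ring must be trans. Trans is the thermodynamic isomer and C-3 is a para-oxygenated benzylic ether, so acid equilibrates it while C-2 stays fixed. The step is placed before the inner ring exists, because C-2' would be just as labile.

**8 to 5 and 6.** The outer ring is cut the same way, at O-4–C-3 and C-8a–O-1. In 6 the halogen is para to the formyl group, so the aryl–O bond forms by SNAr without metal. The iodide of ring B is therefore untouched and saved for the key step.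

**5 back to 1, and 15 back to 11.** Both epoxides come from E-cinnamyl alcohols (4, 13) by Sharpless epoxidation with the same catalyst antipode. The alcohols come from the benzaldehydes 2 and 11 by Horner–Wadsworth–Emmons olefination (3, 12) and hydride reduction. Aldehyde 2 is the methoxymethyl ether of 1, and epoxy alcohol 14 is benzylated to 15 so that only one hydroxyl can be arylated in the key step.

## Alternatives that were turned down

**Alternative 1:** The textbook biomimetic cut of both O–C(sp3) bonds. The forward key step is silver-mediated oxidative coupling of a free ring-B catechol aldehyde with a ring-C para-hydroxycinnamyl alcohol, giving dioxane A1. It was turned down for three reasons: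
- The closure is a quinone-methide trapping under thermodynamic control, so A1 is trans and the cis inner ring is out of reach.
- The radical step has no enantiocontrol and only modest control over which catechol oxygen bonds to the benzylic carbon.
- Two such couplings in sequence would give a set of regio- and diastereomers of 19 that are hard to separate.

**Alternative 2:** The chiral-diol version of the same O–C(sp3) cut. Sharpless asymmetric dihydroxylation of ester 12 would give diol A2. A Mitsunobu etherification at C-2 with a ring-B phenol and acid-induced closure at the benzylic carbon would then give dioxane ester A3. It was turned down because the closure passes through the para-alkoxybenzyl cation and delivers the trans isomer A3, epimeric with the target at C-2'. The route also needs hydroxyl differentiation, phenol protection and ester reduction, so the step count exceeds that of the chosen route without solving the cis problem.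

**Alternative 3:** A [4+2] cut of both inner C–O bonds at once. Ortho-quinone A4 would be generated from a ring-B catechol and combined with (Z)-alkene A5 in an inverse-demand hetero-Diels–Alder reaction, giving cis-dioxane A6 in one step. It was turned down for three reasons:
- No reliable enantiocontrol exists for this pairing, so A6 would be racemic and the second ring would give diastereomers.
- With an electron-rich styrene the addition is expected to be stepwise through a benzylic zwitterion, which erases the Z geometry and leaks to trans.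
- The regiochemistry rests on the weak polarisation of A4, which is itself prone to self-condensation.

Key step: step 11

Remark: the SMILES is taken at face value; it fixes the outer dioxane as trans (2S,3S) and the inner one as cis (2R,3S), and the route is built for exactly this diastereomer.

## Route

Step 1
Reactants: 1 4-hydroxy-3-iodobenzaldehyde
Product: 2 3-iodo-4-(methoxymethoxy)benzaldehyde
Conditions: MOMCl, iPr2NEt, CH2Cl2, 0 °C to rt
Reagents that add atoms: chloromethyl methyl ether, COCCl
Why: Phenol O-alkylation to the methoxymethyl acetal; this group survives hydride, the titanium/peroxide system and hot carbonate, and is cleaved by the acid that later equilibrates the outer ring.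

Step 2
Reactants: 2 3-iodo-4-(methoxymethoxy)benzaldehyde
Product: 3 ethyl (2E)-3-[3-iodo-4-(methoxymethoxy)phenyl]prop-2-enoate
Conditions: (EtO)2P(O)CH2CO2Et, NaH, THF, 0 °C to rt
Reagents that add atoms: triethyl phosphonoacetate, CCOC(=O)CP(=O)(OCC)OCC
Why: Horner–Wadsworth–Emmons olefination of an aryl aldehyde with a stabilised phosphonate anion should give the E-cinnamate.

Step 3
Reactants: 3 ethyl (2E)-3-[3-iodo-4-(methoxymethoxy)phenyl]prop-2-enoate
Product: 4 (2E)-3-[3-iodo-4-(methoxymethoxy)phenyl]prop-2-en-1-ol
Conditions: iBu2AlH, CH2Cl2, −78 °C; aq. potassium sodium tartrate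
Reagents that add atoms: none
Why: 1,2-Reduction of a cinnamate by an aluminium hydride at low temperature gives the allylic alcohol without touching the aryl iodide or the acetal.

Step 4
Reactants: 4 (2E)-3-[3-iodo-4-(methoxymethoxy)phenyl]prop-2-en-1-ol
Product: 5 [(2S,3S)-3-[3-iodo-4-(methoxymethoxy)phenyl]oxiran-2-yl]methanol
Conditions: Ti(OiPr)4 (10 mol %), L-(+)-diethyl tartrate (12 mol %), tBuOOH, 4 Å MS, CH2Cl2, −20 °C
Reagents that add atoms: tert-butyl hydroperoxide, CC(C)(C)OO
Why: Sharpless asymmetric epoxidation; the L-tartrate titanium catalyst delivers oxygen to the face of the E-allylic alcohol that gives the (2S,3S)-epoxide, so both centres are set in one event and are trans because the alkene geometry is conserved.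

Step 5
Reactants: 5 [(2S,3S)-3-[3-iodo-4-(methoxymethoxy)phenyl]oxiran-2-yl]methanol; 6 4-fluoro-3-hydroxybenzaldehyde
Product: 8 (2S,3R)-2-(hydroxymethyl)-3-[3-iodo-4-(methoxymethoxy)phenyl]-2,3-dihydro-1,4-benzodioxine-6-carbaldehyde (cis), via ring-opened fluoro diol 7 (not isolated)
Conditions: Cs2CO3, DMF, 70 °C then 100 °C
Reagents that add atoms: none
Why: Tandem epoxide opening/SNAr: the phenoxide of 6 opens the epoxide at the benzylic carbon by SN2 (inversion) and the secondary alkoxide of 7 then displaces the fluoride para to the formyl group (retention at C-2), closing the six-membered ring in preference to the seven-membered one open to the primary hydroxyl. One inversion and one retention turn the trans-epoxide into the cis-dioxane; the fluoride is armed only after O-alkylation because the phenoxide form of 6 is too electron-rich for intermolecular SNAr.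

Step 6
Reactants: 8 (2S,3R)-2-(hydroxymethyl)-3-[3-iodo-4-(methoxymethoxy)phenyl]-2,3-dihydro-1,4-benzodioxine-6-carbaldehyde
Product: 10 (2S,3S)-3-(4-hydroxy-3-iodophenyl)-2-(hydroxymethyl)-2,3-dihydro-1,4-benzodioxine-6-carbaldehyde (trans), via cis phenol 9 (not isolated)
Conditions: CF3CO2H/CH2Cl2 (1:2), 0 °C to rt; then NaHCO3, MeOH/H2O
Reagents that add atoms: none
Why: Acid cleaves the methoxymethyl acetal, and the benzylic C-3–O-4 bond, activated by the para oxygen of ring B, ionises reversibly to the para-hydroxybenzyl cation and recloses, which should equilibrate C-3 to the more stable trans ring. C-2 is not benzylic and keeps its configuration; this is the thermodynamic epimerisation of a benzylic aryl ether that makes acid-closed 2-aryl-1,4-benzodioxanes trans.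

Step 7
Reactants: 11 3,4-bis(benzyloxy)benzaldehyde
Product: 12 ethyl (2E)-3-[3,4-bis(benzyloxy)phenyl]prop-2-enoate
Conditions: (EtO)2P(O)CH2CO2Et, NaH, THF, 0 °C to rt
Reagents that add atoms: triethyl phosphonoacetate, CCOC(=O)CP(=O)(OCC)OCC
Why: Horner–Wadsworth–Emmons olefination, E-selective as in step 2.

Step 8
Reactants: 12 ethyl (2E)-3-[3,4-bis(benzyloxy)phenyl]prop-2-enoate
Product: 13 (2E)-3-[3,4-bis(benzyloxy)phenyl]prop-2-en-1-ol
Conditions: iBu2AlH, CH2Cl2, −78 °C; aq. potassium sodium tartrate
Reagents that add atoms: none
Why: 1,2-Reduction of the cinnamate to the allylic alcohol; benzyl ethers are inert.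

Step 9
Reactants: 13 (2E)-3-[3,4-bis(benzyloxy)phenyl]prop-2-en-1-ol
Product: 14 [(2S,3S)-3-[3,4-bis(benzyloxy)phenyl]oxiran-2-yl]methanol
Conditions: Ti(OiPr)4 (10 mol %), L-(+)-diethyl tartrate (12 mol %), tBuOOH, 4 Å MS, CH2Cl2, −20 °C
Reagents that add atoms: tert-butyl hydroperoxide, CC(C)(C)OO
Why: Sharpless asymmetric epoxidation with the same catalyst antipode as in step 4 sets C-2 and C-3 of the (2S,3S)-epoxide together; the catalytic, sieve-buffered protocol limits opening of the electron-rich epoxide.

Step 10
Reactants: 14 [(2S,3S)-3-[3,4-bis(benzyloxy)phenyl]oxiran-2-yl]methanol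
Product: 15 (2S,3S)-2-[(benzyloxy)methyl]-3-[3,4-bis(benzyloxy)phenyl]oxirane
Conditions: NaH, BnBr, Bu4NI (cat.), THF, 0 °C
Reagents that add atoms: benzyl bromide, BrCc1ccccc1
Why: Williamson etherification at low temperature, where alkylation of the alkoxide outruns Payne migration; the benzyl ether leaves one hydroxyl for the key step and is removed with the catechol ethers.

Step 11
Reactants: 10 (2S,3S)-3-(4-hydroxy-3-iodophenyl)-2-(hydroxymethyl)-2,3-dihydro-1,4-benzodioxine-6-carbaldehyde; 15 (2S,3S)-2-[(benzyloxy)methyl]-3-[3,4-bis(benzyloxy)phenyl]oxirane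
Product: 17 (2S,3S)-3-{(2R,3S)-3-[(benzyloxy)methyl]-2-[3,4-bis(benzyloxy)phenyl]-2,3-dihydro-1,4-benzodioxin-6-yl}-2-(hydroxymethyl)-2,3-dihydro-1,4-benzodioxine-6-carbaldehyde, via ring-opened iodo alcohol 16 (not isolated)
Conditions: Cs2CO3, DMF, 80 °C; then CuI (10 mol %), 1,10-phenanthroline (20 mol %), 110 °C
Reagents that add atoms: none
Why: The caesium phenoxide of 10 attacks the benzylic epoxide carbon of 15 from the rear (SN2), giving alkoxide 16; monovalent copper then activates the neighbouring C–I bond and transfers the alkoxide to the aryl carbon (Ullmann-type etherification), closing the inner dioxane. The closest known reaction types are the copper-catalysed tandem ring-opening/O-arylation of ortho-halophenols with epoxides to 2,3-dihydro-1,4-benzodioxines and the benzylic opening of 3-arylglycidol derivatives by phenoxides. The ring closes as a six-membered ring by intramolecular aryl–O bond formation (6-exo at the aryl carbon), and no other ring size is possible because the primary hydroxyl of the epoxide fragment is benzylated. C-2' is set by inversion of the (S)-epoxide carbon to R, and C-3' is set by retention because its C–O bond is never broken. Together these convert the trans-epoxide into the cis ring, and the trans ring can only arise through an SN1 leak. The step needs benzylic rather than C-3' attack, which the electron-rich aryl group and the hindered, inductively deactivated CH(CH2OBn) carbon should secure, and SN2 rather than ionisation, which the basic aprotic medium should secure. The aldehyde and the remote primary alcohol of 10 are spectators, and the outer ring sits at its trans minimum, so any reversible quinone-methide opening under base returns it unchanged until the phenoxide is alkylated. In one operation the step joins the two halves, fixes the inner-ring regiochemistry and builds the hardest ring with both of its stereocentres.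

Step 12
Reactants: 17 (2S,3S)-3-{(2R,3S)-3-[(benzyloxy)methyl]-2-[3,4-bis(benzyloxy)phenyl]-2,3-dihydro-1,4-benzodioxin-6-yl}-2-(hydroxymethyl)-2,3-dihydro-1,4-benzodioxine-6-carbaldehyde
Product: 18 (2S,3S)-3-[(2R,3S)-2-(3,4-dihydroxyphenyl)-3-(hydroxymethyl)-2,3-dihydro-1,4-benzodioxin-6-yl]-2-(hydroxymethyl)-2,3-dihydro-1,4-benzodioxine-6-carbaldehyde
Conditions: H2 (1 atm), 10% Pd/C, EtOAc/EtOH, rt, monitored
Reagents that add atoms: none
Why: Hydrogenolysis of the three O-benzyl groups under neutral conditions; the ring-embedded benzylic aryl ethers and the electron-rich aryl aldehyde react more slowly than O-benzyl groups, and no acid or base touches the cis ring once its para phenol is free.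

Step 13
Reactants: 18 (2S,3S)-3-[(2R,3S)-2-(3,4-dihydroxyphenyl)-3-(hydroxymethyl)-2,3-dihydro-1,4-benzodioxin-6-yl]-2-(hydroxymethyl)-2,3-dihydro-1,4-benzodioxine-6-carbaldehyde
Product: 19 (2E)-3-{(2S,3S)-3-[(2R,3S)-2-(3,4-dihydroxyphenyl)-3-(hydroxymethyl)-2,3-dihydro-1,4-benzodioxin-6-yl]-2-(hydroxymethyl)-2,3-dihydro-1,4-benzodioxin-6-yl}prop-2-enal
Conditions: Ph3P=CHCHO (1.2 equiv), THF, 60 °C, argon
Reagents that add atoms: (triphenylphosphoranylidene)acetaldehyde, O=CC=P(c1ccccc1)(c1ccccc1)c1ccccc1
Why: Wittig olefination with a formyl-stabilised ylide gives the E-enal; the ylide is too weakly basic to deprotonate the catechol or the alcohols, and the 3,4-dialkoxy aryl aldehyde is the only electrophile.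

## Compound list

1 | 4-hydroxy-3-iodobenzaldehyde | O=Cc1ccc(O)c(I)c1 | starting material
2 | 3-iodo-4-(methoxymethoxy)benzaldehyde | COCOc1ccc(C=O)cc1I | intermediate
3 | ethyl (2E)-3-[3-iodo-4-(methoxymethoxy)phenyl]prop-2-enoate | CCOC(=O)/C=C/c1ccc(OCOC)c(I)c1 | intermediate
4 | (2E)-3-[3-iodo-4-(methoxymethoxy)phenyl]prop-2-en-1-ol | OC/C=C/c1ccc(OCOC)c(I)c1 | intermediate
5 | [(2S,3S)-3-[3-iodo-4-(methoxymethoxy)phenyl]oxiran-2-yl]methanol | OC[C@@H]1O[C@H]1c1ccc(OCOC)c(I)c1 | intermediate
6 | 4-fluoro-3-hydroxybenzaldehyde | O=Cc1ccc(F)c(O)c1 | starting material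
7 | 3-{(1R,2S)-2,3-dihydroxy-1-[3-iodo-4-(methoxymethoxy)phenyl]propoxy}-4-fluorobenzaldehyde | O=Cc1ccc(F)c(c1)O[C@H](c1ccc(OCOC)c(I)c1)[C@@H](O)CO | intermediate
8 | (2S,3R)-2-(hydroxymethyl)-3-[3-iodo-4-(methoxymethoxy)phenyl]-2,3-dihydro-1,4-benzodioxine-6-carbaldehyde (cis) | O=Cc1ccc2c(c1)O[C@H](c1ccc(OCOC)c(I)c1)[C@H](CO)O2 | intermediate
9 | (2S,3R)-3-(4-hydroxy-3-iodophenyl)-2-(hydroxymethyl)-2,3-dihydro-1,4-benzodioxine-6-carbaldehyde (cis) | O=Cc1ccc2c(c1)O[C@H](c1ccc(O)c(I)c1)[C@H](CO)O2 | intermediate
10 | (2S,3S)-3-(4-hydroxy-3-iodophenyl)-2-(hydroxymethyl)-2,3-dihydro-1,4-benzodioxine-6-carbaldehyde (trans) | O=Cc1ccc2c(c1)O[C@@H](c1ccc(O)c(I)c1)[C@H](CO)O2 | intermediate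
11 | 3,4-bis(benzyloxy)benzaldehyde | O=Cc1ccc(OCc2ccccc2)c(OCc2ccccc2)c1 | starting material
12 | ethyl (2E)-3-[3,4-bis(benzyloxy)phenyl]prop-2-enoate | CCOC(=O)/C=C/c1ccc(OCc2ccccc2)c(OCc2ccccc2)c1 | intermediate
13 | (2E)-3-[3,4-bis(benzyloxy)phenyl]prop-2-en-1-ol | OC/C=C/c1ccc(OCc2ccccc2)c(OCc2ccccc2)c1 | intermediate
14 | [(2S,3S)-3-[3,4-bis(benzyloxy)phenyl]oxiran-2-yl]methanol | OC[C@@H]1O[C@H]1c1ccc(OCc2ccccc2)c(OCc2ccccc2)c1 | intermediate
15 | (2S,3S)-2-[(benzyloxy)methyl]-3-[3,4-bis(benzyloxy)phenyl]oxirane | c1ccccc1COC[C@@H]1O[C@H]1c1ccc(OCc2ccccc2)c(OCc2ccccc2)c1 | intermediate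
16 | (2S,3S)-3-{4-[(1R,2S)-3-(benzyloxy)-1-[3,4-bis(benzyloxy)phenyl]-2-hydroxypropoxy]-3-iodophenyl}-2-(hydroxymethyl)-2,3-dihydro-1,4-benzodioxine-6-carbaldehyde | O=Cc1ccc2c(c1)O[C@@H](c1ccc(O[C@H](c3ccc(OCc4ccccc4)c(OCc4ccccc4)c3)[C@@H](O)COCc3ccccc3)c(I)c1)[C@H](CO)O2 | intermediate
17 | (2S,3S)-3-{(2R,3S)-3-[(benzyloxy)methyl]-2-[3,4-bis(benzyloxy)phenyl]-2,3-dihydro-1,4-benzodioxin-6-yl}-2-(hydroxymethyl)-2,3-dihydro-1,4-benzodioxine-6-carbaldehyde | O=Cc1ccc2c(c1)O[C@@H](c1ccc3c(c1)O[C@@H](COCc1ccccc1)[C@@H](c1ccc(OCc4ccccc4)c(OCc4ccccc4)c1)O3)[C@H](CO)O2 | intermediate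
18 | (2S,3S)-3-[(2R,3S)-2-(3,4-dihydroxyphenyl)-3-(hydroxymethyl)-2,3-dihydro-1,4-benzodioxin-6-yl]-2-(hydroxymethyl)-2,3-dihydro-1,4-benzodioxine-6-carbaldehyde | O=Cc1ccc2c(c1)O[C@@H](c1ccc3c(c1)O[C@@H](CO)[C@@H](c1ccc(O)c(O)c1)O3)[C@H](CO)O2 | intermediate
19 | (2E)-3-{(2S,3S)-3-[(2R,3S)-2-(3,4-dihydroxyphenyl)-3-(hydroxymethyl)-2,3-dihydro-1,4-benzodioxin-6-yl]-2-(hydroxymethyl)-2,3-dihydro-1,4-benzodioxin-6-yl}prop-2-enal | O=C/C=C/c1ccc2c(c1)O[C@@H](c1ccc3c(c1)O[C@@H](CO)[C@@H](c1ccc(O)c(O)c1)O3)[C@H](CO)O2 | target

## Step count and least certain steps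

Total step count: 13. Longest linear sequence: 9 steps (steps 1 to 6, then 11 to 13); the ring-C branch (steps 7 to 10) joins at step 11.

**Step 11 (key step).** Three things may go wrong:
- Copper-mediated arylation by the hindered secondary alkoxide may be slow, so that protodeiodination or intermolecular phenoxide arylation competes.
- The electron-rich epoxide may partly ionise before the phenoxide arrives, which erodes the cis configuration.
- The para-phenoxide of 10 may spend time as a quinone methide in hot base before it is alkylated.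

The fallback sets out from 10 and 15 and returns at 17. The opening is run without copper at lower temperature (Cs2CO3, DMF, 60 °C) and the iodo alcohol 16 is isolated. The ring is then closed by a different C–O bond-forming manifold, palladium-catalysed intramolecular etherification (Pd(OAc)2, 2-(di-tert-butylphosphino)-1,1'-binaphthyl, Cs2CO3, toluene, 70 °C). This is reductive elimination from divalent palladium, which closes 1,4-benzodioxanes from secondary alcohols with retention. No compound outside the list is made (F0).

**Step 6.** Equilibration may stop short of the trans isomer. Alternatively, the open benzylic cation may lose the C-2 proton, which leads to an enol ether and cleavage of the ring-A ether. The fallback sets out from 8 and returns at 10, and swaps the cationic path for an anionic one. The acetal is removed under conditions too mild to ionise the ring (catalytic HCl, iPrOH/THF, rt) and the cis phenol 9 is isolated. Warming with K2CO3 in DMF (80 °C) lets the para-phenoxide expel the ring-A phenoxide (retro-oxa-Michael to a para-quinone methide). Intramolecular 1,6-addition then recloses to the trans ring 10. No compound outside the list is made (F0).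

**Step 5.** The free primary hydroxyl may cause Payne migration of the epoxide before opening, attack at the non-benzylic carbon, or closure through the primary alkoxide to the seven-membered ring. The fallback sets out from 4 and returns at 10. It builds the trans ring directly by two inversions, with the primary hydroxyl blocked:
- Sharpless epoxidation of 4 with D-(−)-diethyl tartrate gives the enantiomeric epoxy alcohol [(2R,3R)-3-[3-iodo-4-(methoxymethoxy)phenyl]oxiran-2-yl]methanol F1.
- NaH and 4-methoxybenzyl chloride give the 4-methoxybenzyl ether (2R,3R)-2-[3-iodo-4-(methoxymethoxy)phenyl]-3-{[(4-methoxybenzyl)oxy]methyl}oxirane F2.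
- The dianion of 3,4-dihydroxybenzaldehyde (NaH, 2.1 equiv, DMSO, 60 °C) opens F2 at the benzylic carbon through its more nucleophilic 3-oxide, giving the hydroxy phenol 4-hydroxy-3-{(1S,2R)-2-hydroxy-1-[3-iodo-4-(methoxymethoxy)phenyl]-3-[(4-methoxybenzyl)oxy]propoxy}benzaldehyde F3.
- Intramolecular Mitsunobu etherification (PPh3, DIAD, THF) by the acidic 4-hydroxyl inverts C-2 and gives the trans-dioxane (2S,3S)-3-[3-iodo-4-(methoxymethoxy)phenyl]-2-{[(4-methoxybenzyl)oxy]methyl}-2,3-dihydro-1,4-benzodioxine-6-carbaldehyde F4.
- CF3CO2H with anisole removes both acid-labile ethers and gives 10.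

**Step 12.** The primary benzyl ether is the slowest to cleave. While it is being removed, the aryl aldehyde may be over-reduced or the ring benzylic C–O bonds may be hydrogenolysed. The fallback sets out from 17 and returns at 18, and masks the aldehyde:
- HC(OMe)3 with catalytic pyridinium tosylate in MeOH at rt gives the dimethyl acetal [(2S,3S)-3-{(2R,3S)-3-[(benzyloxy)methyl]-2-[3,4-bis(benzyloxy)phenyl]-2,3-dihydro-1,4-benzodioxin-6-yl}-6-(dimethoxymethyl)-2,3-dihydro-1,4-benzodioxin-2-yl]methanol F5.
- Hydrogenolysis (H2, Pd/C, EtOAc with a trace of Et3N) can then be driven to completion and gives the acetal tetrol {(2S,3S)-3-[(2R,3S)-2-(3,4-dihydroxyphenyl)-3-(hydroxymethyl)-2,3-dihydro-1,4-benzodioxin-6-yl]-6-(dimethoxymethyl)-2,3-dihydro-1,4-benzodioxin-2-yl}methanol F6.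
- Aqueous acetic acid in THF at rt, far milder than what is needed to ionise the benzylic ethers, releases 18.

## Further compounds

F0 | step 11 | none | none
F0 | step 6 | none | none
F1 | step 5 | [(2R,3R)-3-[3-iodo-4-(methoxymethoxy)phenyl]oxiran-2-yl]methanol | OC[C@H]1O[C@@H]1c1ccc(OCOC)c(I)c1
F2 | step 5 | (2R,3R)-2-[3-iodo-4-(methoxymethoxy)phenyl]-3-{[(4-methoxybenzyl)oxy]methyl}oxirane | COc1ccc(COC[C@H]2O[C@@H]2c2ccc(OCOC)c(I)c2)cc1
F3 | step 5 | 4-hydroxy-3-{(1S,2R)-2-hydroxy-1-[3-iodo-4-(methoxymethoxy)phenyl]-3-[(4-methoxybenzyl)oxy]propoxy}benzaldehyde | O=Cc1ccc(O)c(c1)O[C@@H](c1ccc(OCOC)c(I)c1)[C@H](O)COCc1ccc(OC)cc1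
F4 | step 5 | (2S,3S)-3-[3-iodo-4-(methoxymethoxy)phenyl]-2-{[(4-methoxybenzyl)oxy]methyl}-2,3-dihydro-1,4-benzodioxine-6-carbaldehyde | O=Cc1ccc2c(c1)O[C@@H](c1ccc(OCOC)c(I)c1)[C@H](COCc1ccc(OC)cc1)O2
F5 | step 12 | [(2S,3S)-3-{(2R,3S)-3-[(benzyloxy)methyl]-2-[3,4-bis(benzyloxy)phenyl]-2,3-dihydro-1,4-benzodioxin-6-yl}-6-(dimethoxymethyl)-2,3-dihydro-1,4-benzodioxin-2-yl]methanol | COC(OC)c1ccc2c(c1)O[C@@H](c1ccc3c(c1)O[C@@H](COCc1ccccc1)[C@@H](c1ccc(OCc4ccccc4)c(OCc4ccccc4)c1)O3)[C@H](CO)O2
F6 | step 12 | {(2S,3S)-3-[(2R,3S)-2-(3,4-dihydroxyphenyl)-3-(hydroxymethyl)-2,3-dihydro-1,4-benzodioxin-6-yl]-6-(dimethoxymethyl)-2,3-dihydro-1,4-benzodioxin-2-yl}methanol | COC(OC)c1ccc2c(c1)O[C@@H](c1ccc3c(c1)O[C@@H](CO)[C@@H](c1ccc(O)c(O)c1)O3)[C@H](CO)O2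
A1 | alternative 1 | rac-(2S,3S)-2-[3-(benzyloxy)-4-hydroxyphenyl]-3-(hydroxymethyl)-2,3-dihydro-1,4-benzodioxine-6-carbaldehyde (trans, racemic, one enantiomer drawn) | O=Cc1ccc2c(c1)O[C@@H](CO)[C@H](c1ccc(O)c(OCc3ccccc3)c1)O2
A2 | alternative 2 | ethyl (2S,3R)-3-[3,4-bis(benzyloxy)phenyl]-2,3-dihydroxypropanoate | CCOC(=O)[C@@H](O)[C@H](O)c1ccc(OCc2ccccc2)c(OCc2ccccc2)c1
A3 | alternative 2 | ethyl (2R,3S)-3-[3,4-bis(benzyloxy)phenyl]-7-formyl-2,3-dihydro-1,4-benzodioxine-2-carboxylate (trans) | O=Cc1ccc2c(c1)O[C@@H](C(=O)OCC)[C@H](c1ccc(OCc3ccccc3)c(OCc3ccccc3)c1)O2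
A4 | alternative 3 | 3,4-dioxocyclohexa-1,5-diene-1-carbaldehyde | O=CC1=CC(=O)C(=O)C=C1
A5 | alternative 3 | (2Z)-3-[3,4-bis(benzyloxy)phenyl]prop-2-en-1-ol | OC/C=C\c1ccc(OCc2ccccc2)c(OCc2ccccc2)c1
A6 | alternative 3 | rac-(2R,3S)-2-[3,4-bis(benzyloxy)phenyl]-3-(hydroxymethyl)-2,3-dihydro-1,4-benzodioxine-6-carbaldehyde (cis, racemic, one enantiomer drawn) | O=Cc1ccc2c(c1)O[C@@H](CO)[C@@H](c1ccc(OCc3ccccc3)c(OCc3ccccc3)c1)O2
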